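**Retrosynthetic overview**

1. Tetralin numbering: C1 = CH(aryl), C2/C3 = carbons bearing the CH2OH arms C9/C10, C4 = benzylic CH2, C4a/C8a = fusion carbons; ring A = oxygenated benzo ring (OMe on C6, OH on C7 and C8), ring B = carbocycle, ring C = trimethoxyphenyl.
2. Feature used: C1 is doubly benzylic, with the ortho C8 and para C6 oxygens of ring A and ring C to carry a positive charge, and C2 becomes a carbon acid once C9 and C10 are tied as a γ-lactone with an extra ethyl ester on C2.
3. Target 18 ⇐ diol 17 ⇐ cis-fused lactone 16 ⇐ lactone ester 15 (hydrogenolysis, LiAlH4, Krapcho); 15 ⇐ carbinol 14 by cutting C1–C2 (benzhydryl cation plus enol of the 1,3-dicarbonyl).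
4. 14 ⇐ aldehyde 12 + ring C Grignard 13 (C1–aryl bond); 12 ⇐ ring A Grignard 10 + cyclopropane lactone 9 (C4–C4a bond); 9 ⇐ (S)-epichlorohydrin 6 + diethyl malonate 7, which fixes C3.
5. Ring order: rings A and C are bought as arenes, the lactone ring is made first (step 5), ring B is closed last (step 9), and the lactone is opened by reduction at the end.

Key step: step 9

Remark: the lactone α-carbon (C2) in 11, 12 and 14 and the carbinol carbon (C1) in 14 are carried as epimer mixtures, because step 9 passes through a planar cation and an enol and sets both centres anew.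

**Step 1**
Reactants: 1 5-bromo-1,2,3-trimethoxybenzene
Product: 2 6-bromo-2,3,4-trimethoxybenzaldehyde
Conditions: Cl2CHOMe (1.5 equiv), TiCl4 (2 equiv), CH2Cl2, −10 °C to rt; ice-water
Reagents that add atoms: dichloromethyl methyl ether, COC(Cl)Cl; water, O
Why: Rieche formylation (electrophilic aromatic substitution); the only free positions, C4 and C6 of 1, are equivalent and each is ortho and para to a methoxy group, so a single aldehyde is expected.

**Step 2**
Reactants: 2 6-bromo-2,3,4-trimethoxybenzaldehyde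
Product: 3 6-bromo-2,3-dihydroxy-4-methoxybenzaldehyde
Conditions: BCl3 (2.5 equiv), CH2Cl2, 0 °C to rt; H2O
Reagents that add atoms: none
Why: Chelation-directed BCl3 ether cleavage; boron held by the aldehyde oxygen removes the ortho (C2) methyl, the resulting aryloxyboron chloride reaches the adjacent C3 methoxy, and the remote C4 methoxy is left.

**Step 3**
Reactants: 3 6-bromo-2,3-dihydroxy-4-methoxybenzaldehyde
Product: 4 2,3-bis(benzyloxy)-6-bromo-4-methoxybenzaldehyde
Conditions: BnBr (2.4 equiv), K2CO3 (3 equiv), DMF, 60 °C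
Reagents that add atoms: benzyl bromide, BrCc1ccccc1
Why: Williamson etherification of both phenols; aldehyde and aryl bromide are inert to carbonate.

**Step 4**
Reactants: 4 2,3-bis(benzyloxy)-6-bromo-4-methoxybenzaldehyde
Product: 5 2-[2,3-bis(benzyloxy)-6-bromo-4-methoxyphenyl]-1,3-dioxolane
Conditions: ethylene glycol (5 equiv), TsOH·H2O (5 mol%), toluene, reflux, azeotropic removal of water
Reagents that add atoms: ethylene glycol, OCCO
Why: Acid-catalysed acetalisation masks the aldehyde as a dioxolane that survives Grignard formation; benzyl ethers tolerate catalytic sulfonic acid.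

**Step 5**
Reactants: 6 (S)-epichlorohydrin; 7 diethyl malonate
Product: 9 ethyl (1R,5S)-2-oxo-3-oxabicyclo[3.1.0]hexane-1-carboxylate, via cyclopropylmethanol diester 8 (not isolated)
Conditions: NaOEt (1.05 equiv), EtOH, 0 °C then reflux
Reagents that add atoms: none
Why: Malonate alkylation cascade: the malonate anion opens the epoxide at its CH2, the alkoxide displaces chloride to form a new epoxide, 3-exo-tet opening at the stereogenic carbon (inversion) gives the cyclopropane, and the alkoxide lactonises onto the cis ester, so both centres of 9 derive from the single centre of 6.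

**Step 6**
Reactants: 5 2-[2,3-bis(benzyloxy)-6-bromo-4-methoxyphenyl]-1,3-dioxolane; 9 ethyl (1R,5S)-2-oxo-3-oxabicyclo[3.1.0]hexane-1-carboxylate
Product: 11 ethyl (4S)-4-[3,4-bis(benzyloxy)-2-(1,3-dioxolan-2-yl)-5-methoxybenzyl]-2-oxotetrahydrofuran-3-carboxylate (both epimers at the lactone α-carbon), via ring A aryl Grignard reagent 10 (not isolated)
Conditions: Mg turnings, I2 (crystal), THF, reflux; then CuI (10 mol%), 9 (1.3 equiv), THF, −40 to 0 °C; sat. aq NH4Cl
Reagents that add atoms: none
Why: Copper-catalysed homoconjugate (SN2-type) opening of the doubly activated cyclopropane by an aryl Grignard reagent at the unsubstituted CH2 releases the stabilised magnesium enolate; C5 of 9 is not touched and becomes C4 of the lactone, the future C3.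

**Step 7**
Reactants: 11 ethyl (4S)-4-[3,4-bis(benzyloxy)-2-(1,3-dioxolan-2-yl)-5-methoxybenzyl]-2-oxotetrahydrofuran-3-carboxylate
Product: 12 ethyl (4S)-4-[3,4-bis(benzyloxy)-2-formyl-5-methoxybenzyl]-2-oxotetrahydrofuran-3-carboxylate
Conditions: 1 M aq HCl, THF, rt
Reagents that add atoms: water, O
Why: Acid hydrolysis of an electron-rich aryl dioxolane is fast at room temperature, where lactone, ester and benzyl ethers are stable.

**Step 8**
Reactants: 12 ethyl (4S)-4-[3,4-bis(benzyloxy)-2-formyl-5-methoxybenzyl]-2-oxotetrahydrofuran-3-carboxylate; 1 5-bromo-1,2,3-trimethoxybenzene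
Product: 14 ethyl (4S)-4-{3,4-bis(benzyloxy)-2-[hydroxy(3,4,5-trimethoxyphenyl)methyl]-5-methoxybenzyl}-2-oxotetrahydrofuran-3-carboxylate (epimers at carbinol and α-carbon), via ring C aryl Grignard reagent 13 (not isolated)
Conditions: 1 (2.6 equiv), Mg turnings, THF, 50 °C; then 12 in THF added slowly to 13 at −78 °C, warm to −20 °C; sat. aq NH4Cl
Reagents that add atoms: none
Why: Grignard 1,2-addition with the dicarbonyl masked in the flask: one equivalent turns the acidic α-ethoxycarbonyl lactone into its magnesium enolate, which shields both carbonyls, and a second adds to the aldehyde, the only electrophile left; the carbinol configuration is not controlled because step 9 erases it.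

**Step 9**
Reactants: 14 ethyl (4S)-4-{3,4-bis(benzyloxy)-2-[hydroxy(3,4,5-trimethoxyphenyl)methyl]-5-methoxybenzyl}-2-oxotetrahydrofuran-3-carboxylate
Product: 15 ethyl (3aR,4S,9aS)-5,6-bis(benzyloxy)-7-methoxy-3-oxo-4-(3,4,5-trimethoxyphenyl)-3,4,9,9a-tetrahydronaphtho[2,3-c]furan-3a(1H)-carboxylate (tetralin numbering 1S,2R,3S)
Conditions: Sc(OTf)3 (10 mol%), CH3NO2 (0.01 M), rt to 50 °C
Reagents that add atoms: none
Why: Sc(OTf)3 ionises the diaryl carbinol of either epimer to a planar benzhydryl cation at C1, which is stabilised by the C8 and C6 oxygens of ring A and by ring C and has no β-hydrogen to lose, and the scandium-bound enol of the α-ethoxycarbonyl lactone attacks it through C2, water being the only by-product. The closest known reaction type is the Lewis-acid-catalysed dehydrative SN1 alkylation of 1,3-dicarbonyl compounds by benzhydryl alcohols, here run intramolecularly on the more acidic lactone ester. Ring B closes in a 6-(enolexo) mode, the enol double bond lying outside the new ring, onto a trigonal carbon that is formally endo if the charge is drawn through C8a. C2 is set by the existing C3 centre, because the three-atom link C3–C4–C4a brings C1 to the face of the lactone enol that carries C4 and so should give the cis ring fusion. C1 is set in a chair-like transition state in which ring C is pseudoaxial to avoid the peri C8 benzyloxy group and lies on the face opposite the lactone, where it escapes a 1,3-diaxial contact with the lactone CH2 (C10). The step needs diastereoselection at C1 and C- over O-alkylation and over intermolecular arylation; the first rests on this C3-relayed transition state, the second on the eight-membered ring that O-attack would require and on high dilution.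

**Step 10**
Reactants: 15 ethyl (3aR,4S,9aS)-5,6-bis(benzyloxy)-7-methoxy-3-oxo-4-(3,4,5-trimethoxyphenyl)-3,4,9,9a-tetrahydronaphtho[2,3-c]furan-3a(1H)-carboxylate
Product: 16 (3aR,4S,9aS)-5,6-bis(benzyloxy)-7-methoxy-4-(3,4,5-trimethoxyphenyl)-3a,4,9,9a-tetrahydronaphtho[2,3-c]furan-3(1H)-one
Conditions: LiCl (3 equiv), H2O (3 equiv), DMSO, 150 °C
Reagents that add atoms: none
Why: Krapcho dealkoxycarbonylation: chloride dealkylates the ethyl ester on the quaternary C2, the carboxylate loses CO2, and the lactone enolate is protonated to the cis-fused lactone, which is also the thermodynamic C2 epimer, so C9 ends cis to C10 and trans to ring C.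

**Step 11**
Reactants: 16 (3aR,4S,9aS)-5,6-bis(benzyloxy)-7-methoxy-4-(3,4,5-trimethoxyphenyl)-3a,4,9,9a-tetrahydronaphtho[2,3-c]furan-3(1H)-one
Product: 17 [(1S,2R,3S)-7,8-bis(benzyloxy)-6-methoxy-1-(3,4,5-trimethoxyphenyl)-1,2,3,4-tetrahydronaphthalene-2,3-diyl]dimethanol
Conditions: LiAlH4 (2.5 equiv), THF, 0 °C to rt; careful H2O quench, filtration
Reagents that add atoms: none
Why: LiAlH4 reduction of the lactone to the 1,4-diol; hydride addition to C9 at 0 °C is faster than enolisation, so the cis C2/C3 relationship passes into the diol, and the aryl ethers are inert.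

**Step 12**
Reactants: 17 [(1S,2R,3S)-7,8-bis(benzyloxy)-6-methoxy-1-(3,4,5-trimethoxyphenyl)-1,2,3,4-tetrahydronaphthalene-2,3-diyl]dimethanol
Product: 18 (6S,7R,8S)-6,7-bis(hydroxymethyl)-3-methoxy-8-(3,4,5-trimethoxyphenyl)-5,6,7,8-tetrahydronaphthalene-1,2-diol (target)
Conditions: H2 (1 atm), Pd on carbon (10 wt% Pd), degassed EtOAc/MeOH, rt; isolation under argon
Reagents that add atoms: none
Why: Hydrogenolysis of the two benzyl aryl ethers; the C1 diarylmethine has no heteroatom leaving group and the primary alcohols are not benzylic, so nothing else should be cleaved.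

**Compound list**

1 | 5-bromo-1,2,3-trimethoxybenzene | COc1cc(Br)cc(OC)c1OC | starting material
2 | 6-bromo-2,3,4-trimethoxybenzaldehyde | COc1cc(Br)c(C=O)c(OC)c1OC | intermediate
3 | 6-bromo-2,3-dihydroxy-4-methoxybenzaldehyde | COc1cc(Br)c(C=O)c(O)c1O | intermediate
4 | 2,3-bis(benzyloxy)-6-bromo-4-methoxybenzaldehyde | COc1cc(Br)c(C=O)c(OCc2ccccc2)c1OCc1ccccc1 | intermediate
5 | 2-[2,3-bis(benzyloxy)-6-bromo-4-methoxyphenyl]-1,3-dioxolane | COc1cc(Br)c(C2OCCO2)c(OCc2ccccc2)c1OCc1ccccc1 | intermediate
6 | (S)-epichlorohydrin | ClC[C@@H]1CO1 | starting material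
7 | diethyl malonate | CCOC(=O)CC(=O)OCC | starting material
8 | diethyl (2S)-2-(hydroxymethyl)cyclopropane-1,1-dicarboxylate (formed as its sodium alkoxide) | OC[C@H]1CC1(C(=O)OCC)C(=O)OCC | intermediate (not isolated)
9 | ethyl (1R,5S)-2-oxo-3-oxabicyclo[3.1.0]hexane-1-carboxylate | CCOC(=O)[C@@]12C[C@@H]1COC2=O | intermediate
10 | [3,4-bis(benzyloxy)-2-(1,3-dioxolan-2-yl)-5-methoxyphenyl]magnesium bromide | COc1cc([Mg]Br)c(C2OCCO2)c(OCc2ccccc2)c1OCc1ccccc1 | intermediate (not isolated)
11 | ethyl (4S)-4-[3,4-bis(benzyloxy)-2-(1,3-dioxolan-2-yl)-5-methoxybenzyl]-2-oxotetrahydrofuran-3-carboxylate | COc1cc(C[C@@H]2COC(=O)C2C(=O)OCC)c(C2OCCO2)c(OCc2ccccc2)c1OCc1ccccc1 | intermediate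
12 | ethyl (4S)-4-[3,4-bis(benzyloxy)-2-formyl-5-methoxybenzyl]-2-oxotetrahydrofuran-3-carboxylate | COc1cc(C[C@@H]2COC(=O)C2C(=O)OCC)c(C=O)c(OCc2ccccc2)c1OCc1ccccc1 | intermediate
13 | (3,4,5-trimethoxyphenyl)magnesium bromide | COc1cc([Mg]Br)cc(OC)c1OC | intermediate (not isolated)
14 | ethyl (4S)-4-{3,4-bis(benzyloxy)-2-[hydroxy(3,4,5-trimethoxyphenyl)methyl]-5-methoxybenzyl}-2-oxotetrahydrofuran-3-carboxylate | COc1cc(C[C@@H]3COC(=O)C3C(=O)OCC)c(C(O)c3cc(OC)c(OC)c(OC)c3)c(OCc3ccccc3)c1OCc1ccccc1 | intermediate
15 | ethyl (3aR,4S,9aS)-5,6-bis(benzyloxy)-7-methoxy-3-oxo-4-(3,4,5-trimethoxyphenyl)-3,4,9,9a-tetrahydronaphtho[2,3-c]furan-3a(1H)-carboxylate | COc1cc2c(c(OCc3ccccc3)c1OCc1ccccc1)[C@H](c1cc(OC)c(OC)c(OC)c1)[C@](C(=O)OC3)(C(=O)OCC)[C@@H]3C2 | intermediate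
16 | (3aR,4S,9aS)-5,6-bis(benzyloxy)-7-methoxy-4-(3,4,5-trimethoxyphenyl)-3a,4,9,9a-tetrahydronaphtho[2,3-c]furan-3(1H)-one | COc1cc2c(c(OCc3ccccc3)c1OCc1ccccc1)[C@H](c1cc(OC)c(OC)c(OC)c1)[C@@H](C(=O)OC3)[C@@H]3C2 | intermediate
17 | [(1S,2R,3S)-7,8-bis(benzyloxy)-6-methoxy-1-(3,4,5-trimethoxyphenyl)-1,2,3,4-tetrahydronaphthalene-2,3-diyl]dimethanol | COc1cc2c(c(OCc3ccccc3)c1OCc1ccccc1)[C@H](c1cc(OC)c(OC)c(OC)c1)[C@@H](CO)[C@@H](CO)C2 | intermediate
18 | (6S,7R,8S)-6,7-bis(hydroxymethyl)-3-methoxy-8-(3,4,5-trimethoxyphenyl)-5,6,7,8-tetrahydronaphthalene-1,2-diol | COc1cc2c(c(O)c1O)[C@H](c1cc(OC)c(OC)c(OC)c1)[C@@H](CO)[C@@H](CO)C2 | target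

**Step count and risks**

Total step count: 12. Longest linear sequence: 11 steps (steps 1–4 and 6–12, from 1 to 18); the lactone branch (step 5) joins at step 6.

Steps most likely to fail:

1. Step 9 (ring closure). The weakly enolised lactone ester may capture the cation more slowly than a second molecule attacks C1 by Friedel–Crafts arylation, or than the C8 benzyl group is lost through an ortho-quinone methide. Facial selection at C1 may also be incomplete at the temperature the closure needs. The fallback sets out from 14 and comes back at 15. Treatment of 14 with TMSOTf and Et3N in CH2Cl2 should give ethyl (4S)-4-{3,4-bis(benzyloxy)-5-methoxy-2-[(3,4,5-trimethoxyphenyl)(trimethylsilyloxy)methyl]benzyl}-2-(trimethylsilyloxy)-4,5-dihydrofuran-3-carboxylate F1, in which the carbinol is a silyl ether and the dicarbonyl a silyl ketene acetal. A catalytic amount of TMSOTf at −78 °C then ionises the benzhydryl silyl ether, and the much more nucleophilic silyl ketene acetal closes ring B in a Mukaiyama-type SN1 alkylation to 15. The low temperature should also sharpen the selection at C1.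

2. Step 8 (aryl addition beside the acidic dicarbonyl). The magnesium enolate formed first may add to the neighbouring aldehyde in an intramolecular aldol reaction before the aryl Grignard reagent does, or incomplete enolate formation may let the reagent attack ester or lactone. The fallback sets out from 4 and comes back at 14; ring C is introduced before the coupling. Addition of 13 to aldehyde 4 gives [2,3-bis(benzyloxy)-6-bromo-4-methoxyphenyl](3,4,5-trimethoxyphenyl)methanol F2. t-BuLi (3 equiv, THF, −78 °C) removes the hydroxyl proton and exchanges the bromine to give lithium [2,3-bis(benzyloxy)-6-lithio-4-methoxyphenyl](3,4,5-trimethoxyphenyl)methanolate F3. MgBr2·OEt2 converts this into bromomagnesium [2,3-bis(benzyloxy)-6-(bromomagnesio)-4-methoxyphenyl](3,4,5-trimethoxyphenyl)methanolate F4, which opens lactone 9 under CuI catalysis as in step 6 and gives 14 after NH4Cl work-up. Steps 4 and 7 then fall away.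

3. Step 10 (dealkoxycarbonylation). Chloride attack on the ethyl ester of the crowded quaternary C2 may be slow, and at the temperature required the lactone may be opened at C10 or a benzyl ether lost. The fallback sets out from 15 and comes back at 16. LiOH in THF/H2O opens the lactone and hydrolyses the ester; acidification gives (1S,3S)-7,8-bis(benzyloxy)-3-(hydroxymethyl)-6-methoxy-1-(3,4,5-trimethoxyphenyl)-3,4-dihydronaphthalene-2,2(1H)-dicarboxylic acid F5. Heating in toluene with a trace of TsOH brings about decarboxylation and relactonisation, and DBU equilibrates C2 to the cis-fused lactone 16.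

**Further compounds**

F1 | step 9 | ethyl (4S)-4-{3,4-bis(benzyloxy)-5-methoxy-2-[(3,4,5-trimethoxyphenyl)(trimethylsilyloxy)methyl]benzyl}-2-(trimethylsilyloxy)-4,5-dihydrofuran-3-carboxylate | COc1cc(C[C@@H]2COC(O[Si](C)(C)C)=C2C(=O)OCC)c(C(O[Si](C)(C)C)c2cc(OC)c(OC)c(OC)c2)c(OCc2ccccc2)c1OCc1ccccc1
F2 | step 8 | [2,3-bis(benzyloxy)-6-bromo-4-methoxyphenyl](3,4,5-trimethoxyphenyl)methanol | COc1cc(Br)c(C(O)c2cc(OC)c(OC)c(OC)c2)c(OCc2ccccc2)c1OCc1ccccc1
F3 | step 8 | lithium [2,3-bis(benzyloxy)-6-lithio-4-methoxyphenyl](3,4,5-trimethoxyphenyl)methanolate | COc1cc([Li])c(C(O[Li])c2cc(OC)c(OC)c(OC)c2)c(OCc2ccccc2)c1OCc1ccccc1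
F4 | step 8 | bromomagnesium [2,3-bis(benzyloxy)-6-(bromomagnesio)-4-methoxyphenyl](3,4,5-trimethoxyphenyl)methanolate | COc1cc([Mg]Br)c(C(O[Mg]Br)c2cc(OC)c(OC)c(OC)c2)c(OCc2ccccc2)c1OCc1ccccc1
F5 | step 10 | (1S,3S)-7,8-bis(benzyloxy)-3-(hydroxymethyl)-6-methoxy-1-(3,4,5-trimethoxyphenyl)-3,4-dihydronaphthalene-2,2(1H)-dicarboxylic acid | COc1cc2c(c(OCc3ccccc3)c1OCc1ccccc1)[C@H](c1cc(OC)c(OC)c(OC)c1)C(C(=O)O)(C(=O)O)[C@@H](CO)C2
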